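**Strategy.** The route rests on disconnecting the C1–C6 bond of the ε-ring (the 1,1,5-trimethylcyclohex-4-ene, atoms C1–C6), which joins the quaternary gem-dimethyl carbon C1 to the stereocentre C6, back to an open geranyl-type chain. One proton-initiated cation–olefin closure builds that bond and the ring, places the C4=C5 alkene and relays the epichlorohydrin-derived C3 stereocentre to C6 (trans-1,4) through a chair. The precursor is a (5R)-3,7-dimethylocta-2,7-diene carrying an isopropenyl initiator, an E trisubstituted alkene with a primary allylic acetate, and a non-participating trifluoroacetate on the C3 carbinol. The chain is then attached in one Julia–Kocienski olefination with the C20 dialdehyde crocetindial.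

Key step: step 6

Remarks and assumptions:
- Carotenoid numbering is used for ring and chain atoms (ring C1–C6, chain C7–C15 and C15'–C8').
- Crocetindial (18) is taken as a purchasable carotenoid building block.
- Descriptor check: (R)-epichlorohydrin gives the (5R) open-chain carbinol, which becomes C3 (R); the trans-1,4 closure then gives C6 (R), as in the target.
- PT = 1-phenyl-1H-tetrazol-5-yl. Polyenes 18–20 are handled under argon in dim light.

Step 1
Reactants: 1 (R)-epichlorohydrin; 2 isopropenylmagnesium bromide
Product: 3 (2R)-1-chloro-4-methylpent-4-en-2-ol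
Conditions: CuI (10 mol%), THF, −40 °C → −20 °C; quench with H2O
Reagents that add atoms: none
Why: Copper-catalysed Grignard opening of the epoxide (SN2 at its unsubstituted carbon) is faster than chloride displacement and does not touch the stereocentre.

Step 2
Reactants: 3 (2R)-1-chloro-4-methylpent-4-en-2-ol; 4 lithium acetylide ethylenediamine complex (3 equiv)
Product: 6 (4R)-6-methylhept-6-en-1-yn-4-ol, via epoxide 5 (not isolated)
Conditions: DMSO, 0 °C → rt; quench with H2O
Reagents that add atoms: none
Why: The lithium alkoxide should close to the epoxide (intramolecular Williamson displacement) and a second acetylide should open it at the CH2 terminus (epoxide alkynylation), so the carbinol configuration is retained.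

Step 3
Reactants: 6 (4R)-6-methylhept-6-en-1-yn-4-ol
Product: 9 (2E,5R)-3,7-dimethylocta-2,7-diene-1,5-diol, via alkenylalane 7 (not isolated), via lithium alkenylalanate 8 (not isolated)
Conditions: AlMe3 (3 equiv), Cp2ZrCl2 (0.25 equiv), CH2Cl2, 0 °C → rt; then n-BuLi, THF, −78 °C; (CH2O)n, −78 °C → rt; aq. potassium sodium tartrate
Reagents that add atoms: trimethylaluminium, C[Al](C)C; formaldehyde (from paraformaldehyde), C=O
Why: Negishi carboalumination adds Me–Al syn across the terminal alkyne with aluminium on the terminal carbon, which fixes the E trisubstituted alkene, and the derived alanate is hydroxymethylated with retention of geometry while the isopropenyl group stays inert.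

Step 4
Reactants: 9 (2E,5R)-3,7-dimethylocta-2,7-diene-1,5-diol
Product: 10 (2E,5R)-5-hydroxy-3,7-dimethylocta-2,7-dien-1-yl acetate
Conditions: AcCl (1.05 equiv), 2,4,6-collidine, CH2Cl2, −78 °C
Reagents that add atoms: acetyl chloride, CC(Cl)=O
Why: Kinetic esterification with an acid chloride and a hindered pyridine base at low temperature should acylate the unhindered primary allylic hydroxyl and leave the secondary one.

Step 5
Reactants: 10 (2E,5R)-5-hydroxy-3,7-dimethylocta-2,7-dien-1-yl acetate
Product: 11 (2E,5R)-1-acetoxy-3,7-dimethylocta-2,7-dien-5-yl trifluoroacetate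
Conditions: (CF3CO)2O, pyridine, CH2Cl2, −20 °C → 0 °C; used without chromatography
Reagents that add atoms: trifluoroacetic anhydride, O=C(OC(=O)C(F)(F)F)C(F)(F)F
Why: Acylation of the secondary alcohol with the anhydride (esterification at oxygen, so the R configuration is untouched) installs the labile electron-poor ester last.

Step 6
Reactants: 11 (2E,5R)-1-acetoxy-3,7-dimethylocta-2,7-dien-5-yl trifluoroacetate
Product: 12 [(1R,4R)-2,6,6-trimethyl-4-(trifluoroacetoxy)cyclohex-2-en-1-yl]methyl acetate
Conditions: FSO3H (5 equiv), 2-nitropropane (dilute), −78 °C, 20 min; then Et3N, −78 °C; cold aq. NaHCO3; crude product taken on at once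
Reagents that add atoms: none
Why: Proposed new method: The superacid should protonate the acetate first, which shields the C5=C6 alkene, and then the 1,1-disubstituted alkene to give the tertiary C1 cation; C6 of the E alkene attacks it to form the C1–C6 bond and the six-membered ring by 6-endo-trig closure, and the tertiary C5 cation loses a C4 proton to give C4=C5. The closest known reaction type is the superacid-mediated cation–olefin cyclisation of geranyl acetate to alpha-cyclogeranyl acetate (and of pseudoionone to alpha-ionone), which has not been run with an acyloxy group on C3. The new C6 stereocentre is set by a chair transition state in which the C3 trifluoroacetoxy group lies equatorial, away from the pseudoaxial C1 methyl group, and the E geometry places C7 equatorial, so the trans-1,4 (3R,6R) relation should result. The step needs site-selective initiation, a C1 cation that is neither bridged by the C3 ester nor fragmented at C2–C3, and proton loss from C4; the weakly basic, poorly donating trifluoroacetate and a kinetic quench at −78 °C are meant to secure these, with the proton-loss regiochemistry the least certain.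

Step 7
Reactants: 12 [(1R,4R)-2,6,6-trimethyl-4-(trifluoroacetoxy)cyclohex-2-en-1-yl]methyl acetate
Product: 13 [(1R,4R)-4-hydroxy-2,6,6-trimethylcyclohex-2-en-1-yl]methyl acetate
Conditions: Et3N, MeOH, 0 °C → rt
Reagents that add atoms: none
Why: Amine-catalysed transesterification with methanol cleaves a trifluoroacetate far faster than an acetate and proceeds by acyl–oxygen cleavage, so only the C3 hydroxyl is freed and its configuration is kept.

Step 8
Reactants: 13 [(1R,4R)-4-hydroxy-2,6,6-trimethylcyclohex-2-en-1-yl]methyl acetate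
Product: 14 (1R,4R)-4-(acetoxymethyl)-3,5,5-trimethylcyclohex-2-en-1-yl pivalate
Conditions: PivCl, pyridine, DMAP (cat.), CH2Cl2, 0 °C → rt
Reagents that add atoms: pivaloyl chloride, CC(C)(C)C(Cl)=O
Why: DMAP-catalysed acylation of the secondary allylic alcohol gives a base-stable ester without α-hydrogens that the final hydride step will remove.

Step 9
Reactants: 14 (1R,4R)-4-(acetoxymethyl)-3,5,5-trimethylcyclohex-2-en-1-yl pivalate
Product: 15 (1R,4R)-4-(hydroxymethyl)-3,5,5-trimethylcyclohex-2-en-1-yl pivalate
Conditions: K2CO3, MeOH, 0 °C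
Reagents that add atoms: none
Why: Carbonate-mediated methanolysis (Zemplén-type transesterification) should remove the unhindered acetyl group much faster than the tert-butyl-shielded pivaloyl group.

Step 10
Reactants: 15 (1R,4R)-4-(hydroxymethyl)-3,5,5-trimethylcyclohex-2-en-1-yl pivalate
Product: 16 (1R,4R)-3,5,5-trimethyl-4-{[(1-phenyl-1H-tetrazol-5-yl)sulfanyl]methyl}cyclohex-2-en-1-yl pivalate
Conditions: 1-phenyl-1H-tetrazole-5-thiol, PPh3, DIAD, THF, 0 °C → rt
Reagents that add atoms: 1-phenyl-1H-tetrazole-5-thiol, Sc1nnnn1-c1ccccc1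
Why: Mitsunobu thioetherification of the primary alcohol with an acidic heteroaryl thiol is an SN2 displacement at C7 that involves no stereocentre and runs under non-basic conditions.

Step 11
Reactants: 16 (1R,4R)-3,5,5-trimethyl-4-{[(1-phenyl-1H-tetrazol-5-yl)sulfanyl]methyl}cyclohex-2-en-1-yl pivalate
Product: 17 (1R,4R)-3,5,5-trimethyl-4-{[(1-phenyl-1H-tetrazol-5-yl)sulfonyl]methyl}cyclohex-2-en-1-yl pivalate
Conditions: (NH4)6Mo7O24·4H2O (10 mol%), 30% aq. H2O2, EtOH, 0 °C → rt
Reagents that add atoms: hydrogen peroxide, OO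
Why: Molybdate-catalysed peroxide oxidation of sulfide to sulfone is chemoselective in the presence of the hindered, ester-deactivated trisubstituted alkene.

Step 12
Reactants: 17 (1R,4R)-3,5,5-trimethyl-4-{[(1-phenyl-1H-tetrazol-5-yl)sulfonyl]methyl}cyclohex-2-en-1-yl pivalate; 18 crocetindial (3 equiv)
Product: 19 (3R,6R)-3-(pivaloyloxy)-8'-apo-ε-caroten-8'-al
Conditions: KN(SiMe3)2 (1.2 equiv) added to 17 and 18, THF, −78 °C → rt; quench with H2O
Reagents that add atoms: none
Why: Julia–Kocienski olefination: the metalated PT sulfone adds to one formyl group of the dialdehyde held in excess, and Smiles rearrangement with loss of SO2 and the tetrazolone should form C7=C8 with E preference for an α-methyl enal, while C6 is never α to a carbonyl and cannot epimerise.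

Step 13
Reactants: 19 (3R,6R)-3-(pivaloyloxy)-8'-apo-ε-caroten-8'-al
Product: 20 (3R,6R)-3-hydroxy-8'-apo-ε-caroten-8'-ol (target)
Conditions: i-Bu2AlH (excess), CH2Cl2, −78 °C → −20 °C; aq. potassium sodium tartrate
Reagents that add atoms: none
Why: Hydride reduction with i-Bu2AlH should reduce the conjugated aldehyde 1,2 to the allylic alcohol and cleave the pivalate in the same operation, under non-acidic conditions that spare the allylic C3 carbinol and the polyene.

**Compound list**

1 | (R)-epichlorohydrin, (2R)-2-(chloromethyl)oxirane | ClC[C@H]1CO1 | starting material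
2 | isopropenylmagnesium bromide | CC(=C)[Mg]Br | starting material
3 | (2R)-1-chloro-4-methylpent-4-en-2-ol | ClC[C@H](O)CC(C)=C | intermediate
4 | lithium acetylide ethylenediamine complex | [Li]C#C.NCCN | starting material
5 | (2R)-2-(2-methylprop-2-en-1-yl)oxirane | CC(=C)C[C@@H]1CO1 | intermediate (not isolated)
6 | (4R)-6-methylhept-6-en-1-yn-4-ol | C#CC[C@H](O)CC(C)=C | intermediate
7 | alkenylalane, [(1E,4R)-4-(dimethylalumanyloxy)-2,6-dimethylhepta-1,6-dien-1-yl]dimethylalumane | C[Al](C)/C=C(\C)C[C@H](O[Al](C)C)CC(C)=C | intermediate (not isolated)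
8 | lithium alkenylalanate, lithium butyl[(1E,4R)-4-(dimethylalumanyloxy)-2,6-dimethylhepta-1,6-dien-1-yl]dimethylaluminate | [Li+].CCCC[Al-](C)(C)/C=C(\C)C[C@H](O[Al](C)C)CC(C)=C | intermediate (not isolated)
9 | (2E,5R)-3,7-dimethylocta-2,7-diene-1,5-diol | CC(=C)C[C@@H](O)C/C(C)=C/CO | intermediate
10 | (2E,5R)-5-hydroxy-3,7-dimethylocta-2,7-dien-1-yl acetate | CC(=C)C[C@@H](O)C/C(C)=C/COC(C)=O | intermediate
11 | (2E,5R)-1-acetoxy-3,7-dimethylocta-2,7-dien-5-yl trifluoroacetate | CC(=C)C[C@@H](OC(=O)C(F)(F)F)C/C(C)=C/COC(C)=O | intermediate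
12 | [(1R,4R)-2,6,6-trimethyl-4-(trifluoroacetoxy)cyclohex-2-en-1-yl]methyl acetate | CC1=C[C@H](OC(=O)C(F)(F)F)CC(C)(C)[C@H]1COC(C)=O | intermediate
13 | [(1R,4R)-4-hydroxy-2,6,6-trimethylcyclohex-2-en-1-yl]methyl acetate | CC1=C[C@H](O)CC(C)(C)[C@H]1COC(C)=O | intermediate
14 | (1R,4R)-4-(acetoxymethyl)-3,5,5-trimethylcyclohex-2-en-1-yl pivalate | CC1=C[C@H](OC(=O)C(C)(C)C)CC(C)(C)[C@H]1COC(C)=O | intermediate
15 | (1R,4R)-4-(hydroxymethyl)-3,5,5-trimethylcyclohex-2-en-1-yl pivalate | CC1=C[C@H](OC(=O)C(C)(C)C)CC(C)(C)[C@H]1CO | intermediate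
16 | (1R,4R)-3,5,5-trimethyl-4-{[(1-phenyl-1H-tetrazol-5-yl)sulfanyl]methyl}cyclohex-2-en-1-yl pivalate | CC1=C[C@H](OC(=O)C(C)(C)C)CC(C)(C)[C@H]1CSc1nnnn1-c1ccccc1 | intermediate
17 | (1R,4R)-3,5,5-trimethyl-4-{[(1-phenyl-1H-tetrazol-5-yl)sulfonyl]methyl}cyclohex-2-en-1-yl pivalate | CC1=C[C@H](OC(=O)C(C)(C)C)CC(C)(C)[C@H]1CS(=O)(=O)c1nnnn1-c1ccccc1 | intermediate
18 | crocetindial, (2E,4E,6E,8E,10E,12E,14E)-2,6,11,15-tetramethylhexadeca-2,4,6,8,10,12,14-heptaenedial | O=C/C(C)=C/C=C/C(C)=C/C=C/C=C(C)/C=C/C=C(\C)C=O | starting material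
19 | (3R,6R)-3-(pivaloyloxy)-8'-apo-ε-caroten-8'-al, the all-E C30 aldehyde with the ring of 15 attached at C7 | CC1=C[C@H](OC(=O)C(C)(C)C)CC(C)(C)[C@H]1/C=C/C(C)=C/C=C/C(C)=C/C=C/C=C(C)/C=C/C=C(\C)C=O | intermediate
20 | (3R,6R)-3-hydroxy-8'-apo-ε-caroten-8'-ol, (1R,4R)-4-[(1E,3E,5E,7E,9E,11E,13E,15E)-17-hydroxy-3,7,12,16-tetramethylheptadeca-1,3,5,7,9,11,13,15-octaen-1-yl]-3,5,5-trimethylcyclohex-2-en-1-ol | CC1=C[C@H](O)CC(C)(C)[C@H]1/C=C/C(C)=C/C=C/C(C)=C/C=C/C=C(C)/C=C/C=C(\C)CO | target

**Totals**

Total step count: 13. Longest linear sequence: 13 steps, from 1 to 20.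

**Steps most likely to fail, with fallbacks**

Step 6 (Proposed new method). What may go wrong: the C1 cation is intercepted before ring closure (bridging by the C3 ester, or C2 proton loss followed by ionisation of the then allylic trifluoroacetate). The C5 cation may also shed a methyl or C6 proton instead of the C4 proton, and the allylic trifluoroacetate of the product may ionise in the superacid. The fallback leaves the cationic manifold and uses a known radical cycloisomerisation of dienes, which has its own uncertainty in where the alkene ends up. Setting out from 10, pivaloylation (PivCl, pyridine, DMAP) would give (2E,5R)-1-acetoxy-3,7-dimethylocta-2,7-dien-5-yl pivalate F1. Cobalt-catalysed hydrogen-atom-transfer cycloisomerisation (Co(salen)Cl, salen = N,N'-bis(salicylidene)ethylenediaminate, PhSiH3 cat., benzene, rt) would deliver H• to the isopropenyl group. The tertiary C1 radical would close 6-endo onto C6 through the same chair, with both substituents equatorial, and the alkene would return by hydrogen abstraction from the C5 radical. Alkene isomers would be removed on AgNO3-impregnated silica. This gives 14 directly, where the route is rejoined; steps 5–8 are bypassed.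

Step 12. What may go wrong: incomplete E selectivity at C7=C8, olefination at both formyl groups, and slow addition of the hindered sulfonyl carbanion to a sparingly soluble polyene dialdehyde. The fallback reverses the polarity and builds the chain by phosphorus olefinations with the ring always as the aldehyde; it also bypasses steps 10 and 11. Setting out from 15, Dess–Martin oxidation (NaHCO3 buffer) would give (1R,4R)-4-formyl-3,5,5-trimethylcyclohex-2-en-1-yl pivalate F2. Horner–Wadsworth–Emmons reaction with the lithium anion of diethyl (3-cyano-2-methylallyl)phosphonate (LiN(SiMe3)2, THF, −78 °C) would give (1R,4R)-4-[(1E,3E)-4-cyano-3-methylbuta-1,3-dien-1-yl]-3,5,5-trimethylcyclohex-2-en-1-yl pivalate F3. i-Bu2AlH would reduce the nitrile to the aldehyde and remove the pivalate, giving (2E,4E)-5-[(1R,4R)-4-hydroxy-2,6,6-trimethylcyclohex-2-en-1-yl]-3-methylpenta-2,4-dienal F4. In parallel, mono-olefination of 2,7-dimethylocta-2,4,6-trienedial (in excess) with ethyl (E)-4-(diethoxyphosphoryl)-2-methylbut-2-enoate would give ethyl (2E,4E,6E,8E,10E)-2,6,11-trimethyl-12-oxododeca-2,4,6,8,10-pentaenoate F5. NaBH4 would give ethyl (2E,4E,6E,8E,10E)-12-hydroxy-2,6,11-trimethyldodeca-2,4,6,8,10-pentaenoate F6, and PPh3·HBr would give [(2E,4E,6E,8E,10E)-12-ethoxy-2,7,11-trimethyl-12-oxododeca-2,4,6,8,10-pentaen-1-yl]triphenylphosphonium bromide F7. Wittig coupling of F4 with F7 (NaOMe), followed by thermal equilibration to the all-E isomer, would give ethyl (3R,6R)-3-hydroxy-8'-apo-ε-caroten-8'-oate F8. Reduction with i-Bu2AlH would then give the target 20, where the route is rejoined.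

Step 3. What may go wrong: incomplete hydroxymethylation of the alkenylaluminium species in the presence of the aluminium alkoxide, which would leave the merely protonated alkene. The fallback sets the trisubstituted alkene by alkoxide-directed hydroalumination and cuprate methylation instead of carbometalation. Setting out from 6, double deprotonation (n-BuLi, 2.1 equiv, THF, −78 °C) and paraformaldehyde would give (5R)-7-methyloct-7-en-2-yne-1,5-diol F9. trans-Hydroalumination with NaAlH2(OCH2CH2OMe)2 and iodinolysis (I2, −78 °C) would give (2Z,5R)-3-iodo-7-methylocta-2,7-diene-1,5-diol F10. Methylation with Me2CuLi (excess, Et2O, 0 °C), with retention at the vinylic carbon, would return the E diol 9, where the route is rejoined.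

**Further compounds**

F1 | step 6 | (2E,5R)-1-acetoxy-3,7-dimethylocta-2,7-dien-5-yl pivalate | CC(=C)C[C@@H](OC(=O)C(C)(C)C)C/C(C)=C/COC(C)=O
F2 | step 12 | (1R,4R)-4-formyl-3,5,5-trimethylcyclohex-2-en-1-yl pivalate | CC1=C[C@H](OC(=O)C(C)(C)C)CC(C)(C)[C@H]1C=O
F3 | step 12 | (1R,4R)-4-[(1E,3E)-4-cyano-3-methylbuta-1,3-dien-1-yl]-3,5,5-trimethylcyclohex-2-en-1-yl pivalate | CC1=C[C@H](OC(=O)C(C)(C)C)CC(C)(C)[C@H]1/C=C/C(C)=C/C#N
F4 | step 12 | (2E,4E)-5-[(1R,4R)-4-hydroxy-2,6,6-trimethylcyclohex-2-en-1-yl]-3-methylpenta-2,4-dienal | CC1=C[C@H](O)CC(C)(C)[C@H]1/C=C/C(C)=C/C=O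
F5 | step 12 | ethyl (2E,4E,6E,8E,10E)-2,6,11-trimethyl-12-oxododeca-2,4,6,8,10-pentaenoate | O=C/C(C)=C/C=C/C=C(C)/C=C/C=C(\C)C(=O)OCC
F6 | step 12 | ethyl (2E,4E,6E,8E,10E)-12-hydroxy-2,6,11-trimethyldodeca-2,4,6,8,10-pentaenoate | OC/C(C)=C/C=C/C=C(C)/C=C/C=C(\C)C(=O)OCC
F7 | step 12 | [(2E,4E,6E,8E,10E)-12-ethoxy-2,7,11-trimethyl-12-oxododeca-2,4,6,8,10-pentaen-1-yl]triphenylphosphonium bromide | c1ccccc1[P+](c1ccccc1)(c1ccccc1)C/C(C)=C/C=C/C=C(C)/C=C/C=C(\C)C(=O)OCC.[Br-]
F8 | step 12 | ethyl (3R,6R)-3-hydroxy-8'-apo-ε-caroten-8'-oate | CC1=C[C@H](O)CC(C)(C)[C@H]1/C=C/C(C)=C/C=C/C(C)=C/C=C/C=C(C)/C=C/C=C(\C)C(=O)OCC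
F9 | step 3 | (5R)-7-methyloct-7-en-2-yne-1,5-diol | OCC#CC[C@H](O)CC(C)=C
F10 | step 3 | (2Z,5R)-3-iodo-7-methylocta-2,7-diene-1,5-diol | OC/C=C(\I)C[C@H](O)CC(C)=C
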